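Its constants are assumed; the flask was simulated.

- The vessel was a closed, stirred flask held at constant volume and temperature, in which initiator met impurity and free monomer.

free monomer 20 mM; initiator 0.14 mM; impurity 64 µM; time 3.0 d

    initiator + impurity → spent initiator B (k1 = 3400 M⁻¹ min⁻¹)
    free monomer + initiator → spent initiator A (k2 = 0.012 M⁻¹ min⁻¹)
    free monomer + initiator → living end + monomer in chains (k3 = 0.18 M⁻¹ min⁻¹)
    free monomer + living end → monomer in chains + living end, rate k4*[living end]*[free monomer] (k4 = 2.8 M⁻¹ min⁻¹)

1. average number of monomer units in a chain (chains begun, living or dead) at 3.0 d
2. part of the free monomer that has reacted at 3.0 d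

- the average divides the monomer in chains by the number of chains begun, living and dead together
- run time (flask): 3.0 d

- I counted half-lives of free monomer, and as a yardstick I took every initiator as a living end, which gave a half-life of 1.23 d.
- The first slowing was the impurity: at the initiator charge its lifetime was about 2.10 min, far shorter than the 0.181 d lifetime of initiator among free monomer. As limiting reagent of step 1, it therefore took its 64 µM of initiator first, and this multiplied the rate by 0.543.
- The second slowing was step 2, which competes with step 3 for initiator and multiplied the rate by 0.938.
- Together these gave the chain-growth half-life 2.41 d, the time in which free monomer halves once the living ends stand; the decay is then pseudo-first-order.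
- The third slowing was the wait for living ends, which I counted as 0.181 d lost, so 3.0 d held 1.17 half-lives. That gave me c of 55.5% and dp of 156.
- The forecast gave dp 156 (150 to 162) and c 55% (53% to 57%), with the growth reckoned “less a lag of about 270 min for initiation”; my lag was 260 min.
- The flask gave dp 156 and c 55.6%. Its half-life of free monomer by chain growth read 2.4 d at 1.31 d and 2.4 d at 3.00 d, shorter than the run of 3.0 d, and my 2.41 d stood beside it. For the neighbour flask with 5.0 mM of free monomer I kept 2.41 d and took a lag of 0.723 d, which counted 0.944 half-lives and left 52.0%. That neighbour flask held 51.9% of its free monomer at 3.00 d.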